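**Conventions.** Germacrane numbers are used for the target and kept for every intermediate: C1 ketone carbon, C2/C3 CH2, C4/C5 epoxide carbons, C6 lactone CH–O, C7=C11 butenolide alkene, C8 CH–O(acyl), C9 CH2, C10 CH–CH3, C12 lactone C=O, C13 CH2OAc, C14/C15 the methyls on C10/C4.

**Assumption.** Enone 1, the (3aS,6aS) antipode of the D-ribose-derived isopropylidenedioxycyclopentenone, is taken as a purchasable chiral-pool building block.

## The problem

The target is a germacranolide: a ten-membered carbocycle (C1–C10) with a C1 ketone, an epimerisable C10 methyl centre, a cis-fused trisubstituted C4–C5 epoxide (C3 and C6 on the same side, i.e. derived from a Z alkene), and a butenolide fused at C6–C7 whose tetrasubstituted C7=C11 alkene carries the C13 acetoxymethyl group; C8 carries a 2-(hydroxymethyl)acrylate. A cyclodecane resists direct closure (transannular strain, entropy), and its conformation is a poor guide for setting stereocentres that lie around the perimeter: C5/C6 adjacent (erythro), C6/C8 1,3-syn across sp2 C7, C8/C10 1,3-syn. Only the C6 hydroxyl can steer a neighbour (the epoxide); C8 and C10 need an outside source or a rigid small-ring template. The functional groups are fragile. Acid makes the C1 ketone open the 4,5-epoxide across the ring. Base removes C6–H (γ to the lactone, β to the epoxide) or displaces the C13 allylic acetate. The acrylate is a Michael acceptor with a free hydroxyl. The two esters therefore have to go on last. The feature that the plan exploits is that C1 and C7 are both ketone-level carbons: C7 is the β-carbon of the butenolide, which a C7 ketone delivers by intramolecular olefination from C6–O. They stand 1,5 to each other through C8–C9–C10 and 1,7 through C2–C6. A C1–C7 bond therefore divides the ten-membered ring into a cyclopentane (ring A: C7, C8, C9, C10, C1) and a cycloheptene (ring B: C1–C7), and a 1,2-diol on that bond gives back both ketones on glycol cleavage.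

## Retrosynthesis

**Ester groups (28 ⇒ 27 ⇒ 26 ⇒ 25 ⇒ 21 + 24).** The C8–O acyl bond, the C13–O acetyl bond and the side-chain O–Si bond are cut first. Both esters are electrophilic allylic systems, so they are installed after every organometallic, oxidative and basic step rather than carried through the ring construction. The forward steps are mild acylations and orthogonal deprotections (PMB at C13, silyl at C8 and on the side chain of acid 24), ordered so that the allylic acetate is made after the last DMAP-mediated step.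

**Butenolide (20 ⇒ 19).** The C7=C11 bond is cut to a C7 ketone and a phosphonoacetate on C6–O. Intramolecular Horner–Wadsworth–Emmons closure fixes the geometry of the tetrasubstituted alkene through the five-membered ring; cutting C6–C7 or C11–C12 instead would need a stereodefined tetrasubstituted alkenyl metal. Precursor 19 is a cyclodecane-1,5-dione. The forward step must use a mild base because C6–H of 19 is acidic and β to the epoxide.

**Ten-membered ring (19 ⇒ 18), the key disconnection.** No ring bond is cut; a bond is added, C1–C7. The two ketone carbons of 19 become the carbinol carbons of a ring-fusion cis-diol, bicyclo[5.3.0]decane 18 (its locants coincide with the germacrane numbers). Against any single cut of the cyclodecane, this replaces a medium-ring closure by a cyclopentane and a cycloheptene and puts C4, C5, C6, C8 and C10 on small rings, where cis/trans relationships are predictable. The two carbinol stereocentres at C1 and C7 are erased in the cleavage, so their configuration does not matter. The forward reaction only requires that the C1/C7 diol be the sole free vicinal diol (C6–O acylated, C8–O silylated).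

**Epoxide and C6 (18 ⇒ 13 + 17; 13 ⇒ 12 ⇒ 11).** The ester C–O bond and then the epoxide C–O bonds are cut. With C6–OH free in a cyclohept-2-enol, a hydroxyl-directed epoxidation gives the cis-epoxy alcohol, which is the erythro C5/C6 relationship of the target; after lactonisation this handle is gone, which is why the epoxide is made here. C6 itself comes from enone 11 by catalyst-controlled reduction.

**Ring B and the C6–C7 bond (11 ⇒ 10 ⇒ 8).** C4=C5 is cut by ring-closing metathesis; in a seven-membered ring the Z geometry is obligatory, whereas in the ten-membered ring it would have to be won. The C6–C7 bond is cut to ketone 8 and an acryloyl anion equivalent (lithiated methoxyallene), which brings C5 and C6 in one operation at the correct oxidation level for the metathesis.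

**Ring A adjustments and the C1–C2 bond (8 ⇒ 7 ⇒ 6 ⇒ 5 ⇒ 4).** The C7 ketone is traced to the acetonide-protected C7/C8 diol, and the C1–C2 bond to ketone 4 and a 3-methylbut-3-enyl Grignard reagent. The chain is added while C7/C8 are still tied as the acetonide, so the only carbonyl present is C1. The forward sequence needs one regioselective step: silylation of C8–OH over the more hindered C7–OH.

**C10 methyl (4 ⇒ 3 ⇒ 2 ⇒ 1).** The C10–CH3 bond is cut to the α-iodoenone. Hydrogenation of methyl enone 3 from the convex face of the cis-fused bicycle places the methyl cis to the C8 oxygen. Enolate methylation would give the opposite (trans) isomer. C8 (and the temporary C7 oxygen) come from the chiral pool in 1.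

**Acylating agents (17 ⇐ 16 ⇐ 14 + 15; 24 ⇐ 23 ⇐ 22).** Acid 17 carries the C11–C13 unit with C13–O masked as a PMB ether (a poor leaving group, unlike acetate, on the phosphonate carbanion). Acid 24 is the silyl-protected side chain. Both are two steps from commercial esters.

## Roads not taken

**Alternative 1:** the most obvious cut is C4=C5 of the ten-membered ring by ring-closing metathesis. The forward key step would be metathesis of diene A1 (butenolide and all carbinol centres in place) to (4Z)-cyclodecene A2, then epoxidation. A ten-membered trisubstituted alkene is a poor case for metathesis: ring strain competes with dimerisation and nothing but strain enforces Z. The epoxidation of A2 has no directing hydroxyl (C6–O is already the lactone oxygen), so its face selectivity rests on an unknown macrocycle conformation. C6, C8 and C10 would each need a separate asymmetric reaction on an open chain. The chosen plan runs the same metathesis in a seven-membered ring and epoxidises while C6–OH is free.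

**Alternative 2:** cut C6–C7 together with the lactone C–O bond. The forward step is an intramolecular Nozaki–Hiyama–Kishi addition of the (Z)-β-triflyloxy acrylate of A3 to its cis-epoxy aldehyde; the C6 alkoxide closes onto the cis ester and gives 20 directly. One step would close the macrocycle, form the butenolide and set C6 by Felkin control. But it loads three difficulties on one bond (a fully substituted alkenyl triflate, a ten-membered ring, an epoxy aldehyde). The triflate must come from an α-(alkoxymethyl) β-keto ester that readily loses alkoxide. The C8/C10 pair must again be built acyclically, so the precursor is no simpler than the product.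

**Alternative 3:** ring expansion by anionic oxy-Cope rearrangement. Vinyllithium adds to (S)-isopiperitenone A4, and the alkoxide of divinyl carbinol A5 rearranges to (2Z,6E)-3,7-dimethylcyclodeca-2,6-dienone A6, which has the full C1–C10/C14/C15 skeleton with the Z enone at C4=C5–C6. It reaches the ring in two steps, but A6 is achiral (the terpene stereocentre is erased) and oxygenated only at C6. C8 is an unactivated methylene; an oxygen placed beforehand on the vinyl terminus would be β to the rearrangement enolate and eliminate. C1=C10 must still become the α-methyl ketone and C7 must be elaborated, all on a flexible cyclodecadiene with no control element. The chosen fragmentation delivers both carbonyls and all five stereocentres at the moment the ring appears.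

Key step: step 15

## Route

Step 1
Reactants: 1 (3aS,6aS)-2,2-dimethyl-3a,6a-dihydro-4H-cyclopenta[d][1,3]dioxol-4-one
Product: 2 (3aS,6aS)-5-iodo-2,2-dimethyl-3a,6a-dihydro-4H-cyclopenta[d][1,3]dioxol-4-one
Conditions: I2, pyridine, CH2Cl2, 0 °C → rt
Reagents that add atoms: iodine, II
Why: α-Iodination of a cyclic enone (conjugate addition of pyridine, iodination of the enolate, elimination); only C10, the enone α-carbon, can react and the acetonide stereocentres are untouched.

Step 2
Reactants: 2 (3aS,6aS)-5-iodo-2,2-dimethyl-3a,6a-dihydro-4H-cyclopenta[d][1,3]dioxol-4-one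
Product: 3 (3aS,6aS)-2,2,5-trimethyl-3a,6a-dihydro-4H-cyclopenta[d][1,3]dioxol-4-one
Conditions: Me4Sn, PdCl2(PhCN)2 (5 mol%), AsPh3, CuI, NMP, 80 °C
Reagents that add atoms: tetramethylstannane, C[Sn](C)(C)C
Why: Stille cross-coupling of the alkenyl iodide; the base-free conditions avoid β-elimination of the C8 oxygen from the enone.

Step 3
Reactants: 3 (3aS,6aS)-2,2,5-trimethyl-3a,6a-dihydro-4H-cyclopenta[d][1,3]dioxol-4-one
Product: 4 (3aS,5R,6aS)-2,2,5-trimethyltetrahydro-4H-cyclopenta[d][1,3]dioxol-4-one (methyl cis to the dioxolane oxygens)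
Conditions: H2 (1 atm), 10% Pd/C, EtOAc, rt
Reagents that add atoms: none
Why: Heterogeneous hydrogenation from the convex face of the cis-fused bicycle (anti to the dioxolane) puts hydrogen on that face of C10, so the new C10 methyl centre is cis to the C8 oxygen as in the target (kinetic control).

Step 4
Reactants: 4 (3aS,5R,6aS)-2,2,5-trimethyltetrahydro-4H-cyclopenta[d][1,3]dioxol-4-one
Product: 5 (3aS,4R,5R,6aS)-2,2,5-trimethyl-4-(3-methylbut-3-en-1-yl)tetrahydro-4H-cyclopenta[d][1,3]dioxol-4-ol
Conditions: CH2=C(CH3)CH2CH2MgBr (from 4-bromo-2-methylbut-1-ene and Mg), CeCl3, THF, −78 °C; aq. NH4Cl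
Reagents that add atoms: 3-methylbut-3-en-1-ylmagnesium bromide, C=C(C)CC[Mg]Br
Why: 1,2-Addition of an organocerium reagent, whose low basicity avoids enolisation and hence epimerisation at C10 or β-elimination at C8; attack from the convex face gives the C1 carbinol drawn, a temporary stereocentre that is erased in step 15.

Step 5
Reactants: 5 (3aS,4R,5R,6aS)-2,2,5-trimethyl-4-(3-methylbut-3-en-1-yl)tetrahydro-4H-cyclopenta[d][1,3]dioxol-4-ol
Product: 6 (1R,2S,3S,5R)-5-methyl-1-(3-methylbut-3-en-1-yl)cyclopentane-1,2,3-triol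
Conditions: AcOH/H2O (4:1), 40 °C
Reagents that add atoms: none
Why: Acid-catalysed acetal hydrolysis; the mild aqueous acid leaves the tertiary alcohol and the 1,1-disubstituted alkene alone.

Step 6
Reactants: 6 (1R,2S,3S,5R)-5-methyl-1-(3-methylbut-3-en-1-yl)cyclopentane-1,2,3-triol
Product: 7 (1R,2S,3S,5R)-3-[(tert-butyldimethylsilyl)oxy]-5-methyl-1-(3-methylbut-3-en-1-yl)cyclopentane-1,2-diol
Conditions: TBSCl (1.05 equiv), imidazole, DMF, −20 → 0 °C
Reagents that add atoms: tert-butyldimethylsilyl chloride, CC(C)(C)[Si](C)(C)Cl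
Why: Regioselective silyl ether formation: C8–OH is flanked by a CH2 group, whereas C7–OH sits next to the fully substituted C1 and the tertiary alcohol is inert to TBSCl/imidazole.

Step 7
Reactants: 7 (1R,2S,3S,5R)-3-[(tert-butyldimethylsilyl)oxy]-5-methyl-1-(3-methylbut-3-en-1-yl)cyclopentane-1,2-diol
Product: 8 (2R,3R,5S)-5-[(tert-butyldimethylsilyl)oxy]-2-hydroxy-3-methyl-2-(3-methylbut-3-en-1-yl)cyclopentan-1-one
Conditions: IBX, DMSO, rt
Reagents that add atoms: none
Why: IBX oxidation of the only secondary alcohol; IBX converts 1,2-diols into α-hydroxy ketones without C–C cleavage.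

Step 8
Reactants: 8 (2R,3R,5S)-5-[(tert-butyldimethylsilyl)oxy]-2-hydroxy-3-methyl-2-(3-methylbut-3-en-1-yl)cyclopentan-1-one
Product: 10 1-[(1S,2R,3R,5S)-5-[(tert-butyldimethylsilyl)oxy]-1,2-dihydroxy-3-methyl-2-(3-methylbut-3-en-1-yl)cyclopentyl]prop-2-en-1-one, via methoxyallenyl carbinol 9 (not isolated)
Conditions: methoxyallene, n-BuLi, THF, −78 °C (3 equiv of the lithio reagent), then 8; 1 M HCl, THF, 0 °C
Reagents that add atoms: 1-lithio-1-methoxyallene, [Li]C(OC)=C=C; water, O
Why: 1,2-Addition of lithiated methoxyallene (an acryloyl anion equivalent) to the ketone, expected anti to the C8 silyl ether (C7 is a temporary stereocentre), followed by enol ether hydrolysis to the α'-hydroxy vinyl ketone; the excess reagent covers the free tertiary hydroxyl.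

Step 9
Reactants: 10 1-[(1S,2R,3R,5S)-5-[(tert-butyldimethylsilyl)oxy]-1,2-dihydroxy-3-methyl-2-(3-methylbut-3-en-1-yl)cyclopentyl]prop-2-en-1-one
Product: 11 (1R,7S,8S,10R)-8-[(tert-butyldimethylsilyl)oxy]-1,7-dihydroxy-4,10-dimethylbicyclo[5.3.0]dec-4-en-6-one (cis ring fusion)
Conditions: second-generation Grubbs catalyst RuCl2(=CHPh)(PCy3)(H2IMes) (5 mol%), CH2Cl2, 40 °C
Reagents that add atoms: none
Why: Ring-closing metathesis to a seven-membered trisubstituted enone (C4=C5); the ring size enforces the cis (Z) geometry that the cis-fused epoxide of the target requires.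

Step 10
Reactants: 11 (1R,7S,8S,10R)-8-[(tert-butyldimethylsilyl)oxy]-1,7-dihydroxy-4,10-dimethylbicyclo[5.3.0]dec-4-en-6-one
Product: 12 (1R,6R,7S,8S,10R)-8-[(tert-butyldimethylsilyl)oxy]-4,10-dimethylbicyclo[5.3.0]dec-4-ene-1,6,7-triol
Conditions: (S)-2-methyl-CBS-oxazaborolidine (20 mol%), catecholborane (excess), toluene, −78 °C; MeOH, then aq. NaOH
Reagents that add atoms: none
Why: CBS (oxazaborolidine-catalysed) reduction: with the fully substituted C7 as the large group, the (S)-catalyst should deliver hydride to give the (6R)-allylic alcohol, i.e. C6–O syn to C8–O; the tertiary hydroxyls are capped in situ as catechol borates, which carry no hydride.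

Step 11
Reactants: 12 (1R,6R,7S,8S,10R)-8-[(tert-butyldimethylsilyl)oxy]-4,10-dimethylbicyclo[5.3.0]dec-4-ene-1,6,7-triol
Product: 13 (1R,4R,5S,6R,7S,8S,10R)-8-[(tert-butyldimethylsilyl)oxy]-4,5-epoxy-4,10-dimethylbicyclo[5.3.0]decane-1,6,7-triol
Conditions: VO(acac)2 (5 mol%), t-BuOOH, CH2Cl2, 0 °C
Reagents that add atoms: tert-butyl hydroperoxide, CC(C)(C)OO
Why: Hydroxyl-directed (vanadium-catalysed) epoxidation of a cyclohept-2-enol delivers oxygen cis to the C6 hydroxyl and sets C4 and C5 in the erythro relationship of the target; the tertiary C1–OH lies on the same face as the new epoxide and cannot open it from the back.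

Step 12
Reactants: 14 ethyl 2-(diethoxyphosphoryl)acrylate; 15 4-methoxybenzyl alcohol
Product: 16 ethyl 2-(diethoxyphosphoryl)-3-[(4-methoxybenzyl)oxy]propanoate (racemic)
Conditions: KOt-Bu (10 mol%), THF, 0 °C
Reagents that add atoms: none
Why: Base-catalysed oxa-Michael addition of the alcohol to the doubly activated alkene.

Step 13
Reactants: 16 ethyl 2-(diethoxyphosphoryl)-3-[(4-methoxybenzyl)oxy]propanoate
Product: 17 2-(diethoxyphosphoryl)-3-[(4-methoxybenzyl)oxy]propanoic acid (racemic)
Conditions: LiOH, THF/H2O, 0 °C; 1 M HCl to pH 3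
Reagents that add atoms: lithium hydroxide, [Li+].[OH-]
Why: Saponification of the carboxylic ethyl ester; phosphonate ethyl esters are not cleaved by cold LiOH.

Step 14
Reactants: 13 (1R,4R,5S,6R,7S,8S,10R)-8-[(tert-butyldimethylsilyl)oxy]-4,5-epoxy-4,10-dimethylbicyclo[5.3.0]decane-1,6,7-triol; 17 2-(diethoxyphosphoryl)-3-[(4-methoxybenzyl)oxy]propanoic acid
Product: 18 (1R,4R,5S,6R,7S,8S,10R)-8-[(tert-butyldimethylsilyl)oxy]-4,5-epoxy-1,7-dihydroxy-4,10-dimethylbicyclo[5.3.0]decan-6-yl 2-(diethoxyphosphoryl)-3-[(4-methoxybenzyl)oxy]propanoate (both epimers at the phosphonate carbon)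
Conditions: DCC, DMAP (cat.), CH2Cl2, 0 °C → rt
Reagents that add atoms: none
Why: Steglich esterification; only the secondary C6–OH is acylated because the two tertiary alcohols are unreactive, and this masks the C6/C7 diol ahead of the cleavage.

Step 15
Reactants: 18 (1R,4R,5S,6R,7S,8S,10R)-8-[(tert-butyldimethylsilyl)oxy]-4,5-epoxy-1,7-dihydroxy-4,10-dimethylbicyclo[5.3.0]decan-6-yl 2-(diethoxyphosphoryl)-3-[(4-methoxybenzyl)oxy]propanoate
Product: 19 (4R,5S,6R,8S,10R)-8-[(tert-butyldimethylsilyl)oxy]-4,5-epoxy-4,10-dimethyl-1,7-dioxocyclodecan-6-yl 2-(diethoxyphosphoryl)-3-[(4-methoxybenzyl)oxy]propanoate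
Conditions: Pb(OAc)4, pyridine, CH2Cl2, −20 → 0 °C
Reagents that add atoms: none
Why: Criegee glycol cleavage: the cis-1,2-diol forms a five-membered cyclic diester of tetravalent lead, which collapses in a concerted two-electron fragmentation that breaks the C1–C7 σ bond and turns both carbinol carbons into ketones while lead leaves as Pb(OAc)2. The closest known reaction type is the oxidative cleavage of ring-fusion 1,2-diols of decalins and hydrindanes to cyclodecane- and cyclononanediones. No ring is closed by bond formation: the ten-membered ring appears when the bond shared by rings A and B is cut, so the entropic and transannular cost of a direct cyclodecane closure is never paid. No new stereocentre is formed; the two that are destroyed (C1, C7) were temporary, so any diastereomer at these carbons converges on 19, and C4, C5, C6, C8 and C10 are carried over because none of their bonds is touched. The step needs chemoselectivity for one diol, which the substrate secures: C6–O is acylated and C8–O silylated, so the C1/C7 pair is the only free vicinal diol, and the epoxide, phosphonate and PMB ether are inert to Pb(OAc)4 at low temperature. Pyridine buffers the acetic acid released, which protects the epoxide and keeps the new 1,5-dione from enolising (transannular aldol, β-elimination across C5–C6).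

Step 16
Reactants: 19 (4R,5S,6R,8S,10R)-8-[(tert-butyldimethylsilyl)oxy]-4,5-epoxy-4,10-dimethyl-1,7-dioxocyclodecan-6-yl 2-(diethoxyphosphoryl)-3-[(4-methoxybenzyl)oxy]propanoate
Product: 20 (4R,5S,6S,8S,10R)-8-[(tert-butyldimethylsilyl)oxy]-4,5-epoxy-13-[(4-methoxybenzyl)oxy]-1-oxogermacr-7(11)-en-12,6-olide
Conditions: LiCl, i-Pr2NEt, MeCN, 0 °C → rt
Reagents that add atoms: none
Why: Intramolecular Horner–Wadsworth–Emmons olefination under mild LiCl/amine conditions closes the five-membered unsaturated lactone (5-exo attack of the phosphonate carbanion on the C7 ketone) and creates the tetrasubstituted C7=C11 alkene; the tether cannot reach the C1 ketone.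

Step 17
Reactants: 20 (4R,5S,6S,8S,10R)-8-[(tert-butyldimethylsilyl)oxy]-4,5-epoxy-13-[(4-methoxybenzyl)oxy]-1-oxogermacr-7(11)-en-12,6-olide
Product: 21 (4R,5S,6S,8S,10R)-4,5-epoxy-8-hydroxy-13-[(4-methoxybenzyl)oxy]-1-oxogermacr-7(11)-en-12,6-olide
Conditions: HF·pyridine, pyridine, THF, 0 °C → rt
Reagents that add atoms: none
Why: Fluoride-mediated silyl ether cleavage, buffered with pyridine to protect the 1-oxo-4,5-epoxide from acid.

Step 18
Reactants: 22 ethyl 2-(hydroxymethyl)acrylate
Product: 23 ethyl 2-{[(tert-butyldimethylsilyl)oxy]methyl}acrylate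
Conditions: TBSCl, imidazole, CH2Cl2, 0 °C
Reagents that add atoms: tert-butyldimethylsilyl chloride, CC(C)(C)[Si](C)(C)Cl
Why: Silyl ether formation at the primary allylic alcohol.

Step 19
Reactants: 23 ethyl 2-{[(tert-butyldimethylsilyl)oxy]methyl}acrylate
Product: 24 2-{[(tert-butyldimethylsilyl)oxy]methyl}acrylic acid
Conditions: LiOH, THF/H2O, 0 °C; 1 M HCl to pH 4
Reagents that add atoms: lithium hydroxide, [Li+].[OH-]
Why: Ester saponification; the primary TBS ether survives cold LiOH and a brief, mild acidification.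

Step 20
Reactants: 21 (4R,5S,6S,8S,10R)-4,5-epoxy-8-hydroxy-13-[(4-methoxybenzyl)oxy]-1-oxogermacr-7(11)-en-12,6-olide; 24 2-{[(tert-butyldimethylsilyl)oxy]methyl}acrylic acid
Product: 25 (4R,5S,6S,8S,10R)-8-[(2-{[(tert-butyldimethylsilyl)oxy]methyl}acryloyl)oxy]-4,5-epoxy-13-[(4-methoxybenzyl)oxy]-1-oxogermacr-7(11)-en-12,6-olide
Conditions: DCC, DMAP (cat.), CH2Cl2, 0 °C
Reagents that add atoms: none
Why: Steglich esterification of the C8 alcohol (the open hydroxy ketone is acylated out of its equilibrium with the C1 hemiketal); no allylic acetate is yet present that DMAP could displace.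

Step 21
Reactants: 25 (4R,5S,6S,8S,10R)-8-[(2-{[(tert-butyldimethylsilyl)oxy]methyl}acryloyl)oxy]-4,5-epoxy-13-[(4-methoxybenzyl)oxy]-1-oxogermacr-7(11)-en-12,6-olide
Product: 26 (4R,5S,6S,8S,10R)-8-[(2-{[(tert-butyldimethylsilyl)oxy]methyl}acryloyl)oxy]-4,5-epoxy-13-hydroxy-1-oxogermacr-7(11)-en-12,6-olide
Conditions: DDQ, CH2Cl2/pH 7 phosphate buffer, 0 °C
Reagents that add atoms: none
Why: Oxidative cleavage of the 4-methoxybenzyl ether by DDQ under buffered conditions; the silyl ether, the epoxide and the electron-poor alkenes are inert.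

Step 22
Reactants: 26 (4R,5S,6S,8S,10R)-8-[(2-{[(tert-butyldimethylsilyl)oxy]methyl}acryloyl)oxy]-4,5-epoxy-13-hydroxy-1-oxogermacr-7(11)-en-12,6-olide
Product: 27 (4R,5S,6S,8S,10R)-13-acetoxy-8-[(2-{[(tert-butyldimethylsilyl)oxy]methyl}acryloyl)oxy]-4,5-epoxy-1-oxogermacr-7(11)-en-12,6-olide
Conditions: Ac2O, pyridine, CH2Cl2, 0 °C
Reagents that add atoms: acetic anhydride, CC(=O)OC(C)=O
Why: Acetylation of the primary allylic alcohol with Ac2O/pyridine, without a stronger nucleophilic base that could displace the new allylic acetate in SN2' fashion.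

Step 23
Reactants: 27 (4R,5S,6S,8S,10R)-13-acetoxy-8-[(2-{[(tert-butyldimethylsilyl)oxy]methyl}acryloyl)oxy]-4,5-epoxy-1-oxogermacr-7(11)-en-12,6-olide
Product: 28 CNP0258719.1, (4R,5S,6S,8S,10R)-13-acetoxy-4,5-epoxy-8-{[2-(hydroxymethyl)acryloyl]oxy}-1-oxogermacr-7(11)-en-12,6-olide
Conditions: HF·pyridine, pyridine, THF, 0 °C
Reagents that add atoms: none
Why: Buffered fluoride cleavage of the primary silyl ether frees the hydroxymethyl acrylate; the weakly acidic fluoride source avoids acyl migration, loss of the C13 acetate and epoxide opening.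

## Compound list

1 | (3aS,6aS)-2,2-dimethyl-3a,6a-dihydro-4H-cyclopenta[d][1,3]dioxol-4-one | O=C1C=C[C@@H]2OC(C)(C)O[C@H]12 | starting material
2 | (3aS,6aS)-5-iodo-2,2-dimethyl-3a,6a-dihydro-4H-cyclopenta[d][1,3]dioxol-4-one | O=C1C(I)=C[C@@H]2OC(C)(C)O[C@H]12 | intermediate
3 | (3aS,6aS)-2,2,5-trimethyl-3a,6a-dihydro-4H-cyclopenta[d][1,3]dioxol-4-one | O=C1C(C)=C[C@@H]2OC(C)(C)O[C@H]12 | intermediate
4 | (3aS,5R,6aS)-2,2,5-trimethyltetrahydro-4H-cyclopenta[d][1,3]dioxol-4-one | C[C@@H]1C[C@@H]2OC(C)(C)O[C@@H]2C1=O | intermediate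
5 | (3aS,4R,5R,6aS)-2,2,5-trimethyl-4-(3-methylbut-3-en-1-yl)tetrahydro-4H-cyclopenta[d][1,3]dioxol-4-ol | C[C@@H]1C[C@@H]2OC(C)(C)O[C@@H]2[C@@]1(O)CCC(C)=C | intermediate
6 | (1R,2S,3S,5R)-5-methyl-1-(3-methylbut-3-en-1-yl)cyclopentane-1,2,3-triol | C[C@@H]1C[C@H](O)[C@H](O)[C@@]1(O)CCC(C)=C | intermediate
7 | (1R,2S,3S,5R)-3-[(tert-butyldimethylsilyl)oxy]-5-methyl-1-(3-methylbut-3-en-1-yl)cyclopentane-1,2-diol | C[C@@H]1C[C@H](O[Si](C)(C)C(C)(C)C)[C@H](O)[C@@]1(O)CCC(C)=C | intermediate
8 | (2R,3R,5S)-5-[(tert-butyldimethylsilyl)oxy]-2-hydroxy-3-methyl-2-(3-methylbut-3-en-1-yl)cyclopentan-1-one | C[C@@H]1C[C@H](O[Si](C)(C)C(C)(C)C)C(=O)[C@@]1(O)CCC(C)=C | intermediate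
9 | (1S,2R,3R,5S)-5-[(tert-butyldimethylsilyl)oxy]-1-(1-methoxypropa-1,2-dien-1-yl)-3-methyl-2-(3-methylbut-3-en-1-yl)cyclopentane-1,2-diol (C7 as expected from attack anti to the silyl ether) | C[C@@H]1C[C@H](O[Si](C)(C)C(C)(C)C)[C@@](O)(C(OC)=C=C)[C@@]1(O)CCC(C)=C | intermediate
10 | 1-[(1S,2R,3R,5S)-5-[(tert-butyldimethylsilyl)oxy]-1,2-dihydroxy-3-methyl-2-(3-methylbut-3-en-1-yl)cyclopentyl]prop-2-en-1-one | C[C@@H]1C[C@H](O[Si](C)(C)C(C)(C)C)[C@@](O)(C(=O)C=C)[C@@]1(O)CCC(C)=C | intermediate
11 | (1R,7S,8S,10R)-8-[(tert-butyldimethylsilyl)oxy]-1,7-dihydroxy-4,10-dimethylbicyclo[5.3.0]dec-4-en-6-one | C[C@@H]1C[C@H](O[Si](C)(C)C(C)(C)C)[C@@]2(O)C(=O)C=C(C)CC[C@@]12O | intermediate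
12 | (1R,6R,7S,8S,10R)-8-[(tert-butyldimethylsilyl)oxy]-4,10-dimethylbicyclo[5.3.0]dec-4-ene-1,6,7-triol | C[C@@H]1C[C@H](O[Si](C)(C)C(C)(C)C)[C@@]2(O)[C@H](O)C=C(C)CC[C@@]12O | intermediate
13 | (1R,4R,5S,6R,7S,8S,10R)-8-[(tert-butyldimethylsilyl)oxy]-4,5-epoxy-4,10-dimethylbicyclo[5.3.0]decane-1,6,7-triol | C[C@@H]1C[C@H](O[Si](C)(C)C(C)(C)C)[C@@]2(O)[C@H](O)[C@@H]3O[C@]3(C)CC[C@@]12O | intermediate
14 | ethyl 2-(diethoxyphosphoryl)acrylate | CCOC(=O)C(=C)P(=O)(OCC)OCC | starting material
15 | 4-methoxybenzyl alcohol | COc1ccc(CO)cc1 | starting material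
16 | ethyl 2-(diethoxyphosphoryl)-3-[(4-methoxybenzyl)oxy]propanoate (racemic) | CCOC(=O)C(COCc1ccc(OC)cc1)P(=O)(OCC)OCC | intermediate
17 | 2-(diethoxyphosphoryl)-3-[(4-methoxybenzyl)oxy]propanoic acid (racemic) | OC(=O)C(COCc1ccc(OC)cc1)P(=O)(OCC)OCC | intermediate
18 | (1R,4R,5S,6R,7S,8S,10R)-8-[(tert-butyldimethylsilyl)oxy]-4,5-epoxy-1,7-dihydroxy-4,10-dimethylbicyclo[5.3.0]decan-6-yl 2-(diethoxyphosphoryl)-3-[(4-methoxybenzyl)oxy]propanoate | C[C@@H]1C[C@H](O[Si](C)(C)C(C)(C)C)[C@@]2(O)[C@H](OC(=O)C(COCc4ccc(OC)cc4)P(=O)(OCC)OCC)[C@@H]3O[C@]3(C)CC[C@@]12O | intermediate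
19 | (4R,5S,6R,8S,10R)-8-[(tert-butyldimethylsilyl)oxy]-4,5-epoxy-4,10-dimethyl-1,7-dioxocyclodecan-6-yl 2-(diethoxyphosphoryl)-3-[(4-methoxybenzyl)oxy]propanoate | CC(C)(C)[Si](C)(C)O[C@H]1C[C@@H](C)C(=O)CC[C@@]2(C)O[C@H]2[C@@H](OC(=O)C(COCc2ccc(OC)cc2)P(=O)(OCC)OCC)C1=O | intermediate
20 | (4R,5S,6S,8S,10R)-8-[(tert-butyldimethylsilyl)oxy]-4,5-epoxy-13-[(4-methoxybenzyl)oxy]-1-oxogermacr-7(11)-en-12,6-olide | CC(C)(C)[Si](C)(C)O[C@H]1C[C@@H](C)C(=O)CC[C@@]2(C)O[C@H]2[C@H]2OC(=O)C(COCc3ccc(OC)cc3)=C12 | intermediate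
21 | (4R,5S,6S,8S,10R)-4,5-epoxy-8-hydroxy-13-[(4-methoxybenzyl)oxy]-1-oxogermacr-7(11)-en-12,6-olide | O[C@H]1C[C@@H](C)C(=O)CC[C@@]2(C)O[C@H]2[C@H]2OC(=O)C(COCc3ccc(OC)cc3)=C12 | intermediate
22 | ethyl 2-(hydroxymethyl)acrylate | CCOC(=O)C(=C)CO | starting material
23 | ethyl 2-{[(tert-butyldimethylsilyl)oxy]methyl}acrylate | CCOC(=O)C(=C)CO[Si](C)(C)C(C)(C)C | intermediate
24 | 2-{[(tert-butyldimethylsilyl)oxy]methyl}acrylic acid | OC(=O)C(=C)CO[Si](C)(C)C(C)(C)C | intermediate
25 | (4R,5S,6S,8S,10R)-8-[(2-{[(tert-butyldimethylsilyl)oxy]methyl}acryloyl)oxy]-4,5-epoxy-13-[(4-methoxybenzyl)oxy]-1-oxogermacr-7(11)-en-12,6-olide | C=C(CO[Si](C)(C)C(C)(C)C)C(=O)O[C@H]1C[C@@H](C)C(=O)CC[C@@]2(C)O[C@H]2[C@H]2OC(=O)C(COCc3ccc(OC)cc3)=C12 | intermediate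
26 | (4R,5S,6S,8S,10R)-8-[(2-{[(tert-butyldimethylsilyl)oxy]methyl}acryloyl)oxy]-4,5-epoxy-13-hydroxy-1-oxogermacr-7(11)-en-12,6-olide | C=C(CO[Si](C)(C)C(C)(C)C)C(=O)O[C@H]1C[C@@H](C)C(=O)CC[C@@]2(C)O[C@H]2[C@H]2OC(=O)C(CO)=C12 | intermediate
27 | (4R,5S,6S,8S,10R)-13-acetoxy-8-[(2-{[(tert-butyldimethylsilyl)oxy]methyl}acryloyl)oxy]-4,5-epoxy-1-oxogermacr-7(11)-en-12,6-olide | C=C(CO[Si](C)(C)C(C)(C)C)C(=O)O[C@H]1C[C@@H](C)C(=O)CC[C@@]2(C)O[C@H]2[C@H]2OC(=O)C(COC(C)=O)=C12 | intermediate
28 | CNP0258719.1, (4R,5S,6S,8S,10R)-13-acetoxy-4,5-epoxy-8-{[2-(hydroxymethyl)acryloyl]oxy}-1-oxogermacr-7(11)-en-12,6-olide | C=C(CO)C(=O)O[C@H]1C[C@@H](C)C(=O)CC[C@@]2(C)O[C@H]2[C@H]2OC(=O)C(COC(C)=O)=C12 | target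

## Step count and least certain steps

Total: 23 steps. Longest linear sequence: 19 steps (1–11, 14–17, 20–23); steps 12–13 and 18–19 are two-step side branches.

**Step 15 (key step).** The most likely failure is not the cleavage itself but what the medium does to its product. The lead salts are Lewis acidic and acetic acid is released, which may open the epoxide or enolise the strained, doubly α-oxygenated C7 ketone of the new 1,5-dione (transannular aldol, epimerisation at C6/C8, β-elimination across C5–C6). The fallback sets out from 18 and cuts the same bond at the alkene level without metal or acid. Thiocarbonyldiimidazole (toluene, 80 °C) converts the cis-diol into cyclic thionocarbonate F1. 1,3-Dimethyl-2-phenyl-1,3,2-diazaphospholidine (40 °C, Corey–Winter olefination) gives the tetrasubstituted C1=C7 alkene F2. Ozonolysis (O3, CH2Cl2/MeOH, −78 °C, then Me2S) of this most electron-rich alkene returns to 19.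

**Step 16.** Two processes compete with ring closure. The phosphonate carbanion may lose 4-methoxybenzyl alkoxide (retro-oxa-Michael) before it reaches the ketone. The base may also remove C6–H of the α-acyloxy ketone, which opens the epoxide by β-elimination. The fallback sets out from 13 and avoids both a carbanion with a β-leaving group and an amine base. Acryloyl chloride (i-Pr2NEt, −78 °C) gives acrylate F8. Glycol cleavage as in step 15 gives dione acrylate F9. A phosphine-catalysed intramolecular Morita–Baylis–Hillman reaction (PMe3, THF/t-BuOH) onto the activated C7 ketone gives α-methylene-β-hydroxy lactone F10. Ac2O/DMAP acetylates the tertiary allylic alcohol and transposes it (SN2') to the conjugated primary acetate F11, which already carries the C13 acetate. HF·pyridine gives alcohol F12, and Steglich esterification with 24 rejoins the route at 27 (steps 21 and 22 are then not needed).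

**Step 10.** Poor facial selectivity in the hydride transfer is likely. The desired hydride delivery is to the concave face of the cis-fused bicycle, against its steric bias, and it is not certain which arm of the ketone the catalyst treats as the large group. The fallback sets out from 11 and uses the substrate bias instead. Luche reduction (NaBH4, CeCl3·7H2O, MeOH, −78 °C) from the convex face should give the (6S)-epimer F6. Mitsunobu inversion with 4-nitrobenzoic acid (PPh3, DIAD) gives (6R)-4-nitrobenzoate F7, and methanolysis (K2CO3, MeOH) returns to 12.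

**Step 8.** The basic organolithium may enolise the hindered α-silyloxy ketone (recovered or C8-epimerised ketone) instead of adding. During the acidic unmasking, the α-hydroxy enone may undergo α-ketol rearrangement or oxa-Michael closure. The fallback sets out from 8 with a non-basic allylation. Indium-mediated Barbier addition of 3-bromoprop-1-enyl benzoate (In powder, THF/H2O) gives benzoate F3 (C6 epimers). Metathesis as in step 9 gives cycloheptenyl benzoate F4, methanolysis (K2CO3, MeOH) gives triol F5, and IBX oxidation of the allylic alcohol returns to 11, where C6 is reset by step 10.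

## Further compounds

F1 | step 15 | cyclic C1,C7-thionocarbonate of 18 | C[C@@H]1C[C@H](O[Si](C)(C)C(C)(C)C)[C@@]2(OC(=S)O4)[C@H](OC(=O)C(COCc5ccc(OC)cc5)P(=O)(OCC)OCC)[C@@H]3O[C@]3(C)CC[C@@]124
F2 | step 15 | (4R,5S,6S,8S,10R)-8-[(tert-butyldimethylsilyl)oxy]-4,5-epoxy-4,10-dimethylbicyclo[5.3.0]dec-1(7)-en-6-yl 2-(diethoxyphosphoryl)-3-[(4-methoxybenzyl)oxy]propanoate | C[C@@H]1C[C@H](O[Si](C)(C)C(C)(C)C)C2=C1CC[C@@]3(C)O[C@H]3[C@H]2OC(=O)C(COCc4ccc(OC)cc4)P(=O)(OCC)OCC
F3 | step 8 | 1-[(1S,2R,3R,5S)-5-[(tert-butyldimethylsilyl)oxy]-1,2-dihydroxy-3-methyl-2-(3-methylbut-3-en-1-yl)cyclopentyl]prop-2-en-1-yl benzoate (C6 epimers) | C[C@@H]1C[C@H](O[Si](C)(C)C(C)(C)C)[C@@](O)(C(OC(=O)c2ccccc2)C=C)[C@@]1(O)CCC(C)=C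
F4 | step 8 | (1R,7S,8S,10R)-8-[(tert-butyldimethylsilyl)oxy]-1,7-dihydroxy-4,10-dimethylbicyclo[5.3.0]dec-4-en-6-yl benzoate (C6 epimers) | C[C@@H]1C[C@H](O[Si](C)(C)C(C)(C)C)[C@@]2(O)C(OC(=O)c3ccccc3)C=C(C)CC[C@@]12O
F5 | step 8 | (1R,7S,8S,10R)-8-[(tert-butyldimethylsilyl)oxy]-4,10-dimethylbicyclo[5.3.0]dec-4-ene-1,6,7-triol (C6 epimers) | C[C@@H]1C[C@H](O[Si](C)(C)C(C)(C)C)[C@@]2(O)C(O)C=C(C)CC[C@@]12O
F6 | step 10 | (1R,6S,7S,8S,10R)-8-[(tert-butyldimethylsilyl)oxy]-4,10-dimethylbicyclo[5.3.0]dec-4-ene-1,6,7-triol (6-epi-12) | C[C@@H]1C[C@H](O[Si](C)(C)C(C)(C)C)[C@@]2(O)[C@@H](O)C=C(C)CC[C@@]12O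
F7 | step 10 | (1R,6R,7S,8S,10R)-8-[(tert-butyldimethylsilyl)oxy]-1,7-dihydroxy-4,10-dimethylbicyclo[5.3.0]dec-4-en-6-yl 4-nitrobenzoate | C[C@@H]1C[C@H](O[Si](C)(C)C(C)(C)C)[C@@]2(O)[C@H](OC(=O)c3ccc(cc3)[N+](=O)[O-])C=C(C)CC[C@@]12O
F8 | step 16 | (1R,4R,5S,6R,7S,8S,10R)-8-[(tert-butyldimethylsilyl)oxy]-4,5-epoxy-1,7-dihydroxy-4,10-dimethylbicyclo[5.3.0]decan-6-yl acrylate | C[C@@H]1C[C@H](O[Si](C)(C)C(C)(C)C)[C@@]2(O)[C@H](OC(=O)C=C)[C@@H]3O[C@]3(C)CC[C@@]12O
F9 | step 16 | (4R,5S,6R,8S,10R)-8-[(tert-butyldimethylsilyl)oxy]-4,5-epoxy-4,10-dimethyl-1,7-dioxocyclodecan-6-yl acrylate | CC(C)(C)[Si](C)(C)O[C@H]1C[C@@H](C)C(=O)CC[C@@]2(C)O[C@H]2[C@@H](OC(=O)C=C)C1=O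
F10 | step 16 | (4R,5S,6R,8S,10R)-8-[(tert-butyldimethylsilyl)oxy]-4,5-epoxy-7-hydroxy-1-oxogermacr-11(13)-en-12,6-olide (C7 unassigned) | CC(C)(C)[Si](C)(C)O[C@H]1C[C@@H](C)C(=O)CC[C@@]2(C)O[C@H]2[C@H]2OC(=O)C(=C)C12O
F11 | step 16 | (4R,5S,6S,8S,10R)-13-acetoxy-8-[(tert-butyldimethylsilyl)oxy]-4,5-epoxy-1-oxogermacr-7(11)-en-12,6-olide | CC(C)(C)[Si](C)(C)O[C@H]1C[C@@H](C)C(=O)CC[C@@]2(C)O[C@H]2[C@H]2OC(=O)C(COC(C)=O)=C12
F12 | step 16 | (4R,5S,6S,8S,10R)-13-acetoxy-4,5-epoxy-8-hydroxy-1-oxogermacr-7(11)-en-12,6-olide | O[C@H]1C[C@@H](C)C(=O)CC[C@@]2(C)O[C@H]2[C@H]2OC(=O)C(COC(C)=O)=C12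
A1 | alternative 1 | seco-C4/C5 diene: (5R)-4-[(1S,3R)-1-[(tert-butyldimethylsilyl)oxy]-3,7-dimethyl-4-oxooct-7-en-1-yl]-3-{[(4-methoxybenzyl)oxy]methyl}-5-vinylfuran-2(5H)-one | C=C(C)CCC(=O)[C@H](C)C[C@H](O[Si](C)(C)C(C)(C)C)C1=C(COCc2ccc(OC)cc2)C(=O)O[C@@H]1C=C
A2 | alternative 1 | (4Z,6R,8S,10R)-8-[(tert-butyldimethylsilyl)oxy]-13-[(4-methoxybenzyl)oxy]-1-oxogermacra-4,7(11)-dien-12,6-olide | CC(C)(C)[Si](C)(C)O[C@H]1C[C@@H](C)C(=O)CC/C(C)=C\[C@H]2OC(=O)C(COCc3ccc(OC)cc3)=C12
A3 | alternative 2 | methyl (Z)-4-[(tert-butyldimethylsilyl)oxy]-9-[(2R,3R)-3-formyl-2-methyloxiran-2-yl]-2-{[(4-methoxybenzyl)oxy]methyl}-6-methyl-7-oxo-3-[(trifluoromethylsulfonyl)oxy]non-2-enoate (C4 S, C6 R of the chain) | O=C[C@@H]1O[C@]1(C)CCC(=O)[C@H](C)C[C@H](O[Si](C)(C)C(C)(C)C)/C(OS(=O)(=O)C(F)(F)F)=C(\COCc1ccc(OC)cc1)C(=O)OC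
A4 | alternative 3 | (S)-isopiperitenone, (S)-3-methyl-6-(prop-1-en-2-yl)cyclohex-2-en-1-one | CC1=CC(=O)[C@@H](CC1)C(C)=C
A5 | alternative 3 | trans-3-methyl-6-(prop-1-en-2-yl)-1-vinylcyclohex-2-en-1-ol (vinyl trans to isopropenyl) | CC1=C[C@@](O)(C=C)[C@@H](CC1)C(C)=C
A6 | alternative 3 | (2Z,6E)-3,7-dimethylcyclodeca-2,6-dien-1-one | O=C1/C=C(C)\CC/C=C(C)/CCC1
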